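A small charge of reagent tempted me to the usual bench count: with 0.600 equiv against the starting material, reckon the yield on the smaller charge and expect that much target. Three flasks were to test this, south, south-west and south-east, differing in time.

| flask | starting material | reagent | remark | time |
|---|---|---|---|---|
| Tuesday's | 0.050 M | 0.90 equiv | run made earlier |  |
| south | 0.050 M | 0.600 equiv |  | 2.5 d |
| south-west | 0.050 M | 0.600 equiv |  | 6.0 d |
| south-east | 0.050 M | 0.600 equiv |  | 15 d |

Tuesday's run (percent of the starting material charged)

| time / h | target / % | intermediate D / % | starting material / % | over-reaction product / % | isomer of the product / % | intermediate A / % |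
|---|---|---|---|---|---|---|
| 2.50 | 7.2 | 0 | 82.4 | 1.3 | 0.2 | 7.0 |
| 6.00 | 15.0 | 2.5 | 65.0 | 0.7 | 0.5 | 11.9 |
| 12.0 | 20.8 | 6.4 | 43.9 | 2.8 | 1.0 | 17.1 |
| 20.0 | 24.3 | 12.4 | 28.6 | 5.3 | 0.8 | 17.7 |

(scatter of a reading: 0.5 percentage points)

- the earlier runs were read with a standard deviation of 0.5 percentage points

* which of these there is most of at the end, counted by the starting material in it, south (target / over-reaction product / intermediate A / isomer of the product / intermediate D)
* which of these there is most of at the end, counted by the starting material in it, south-west (target / over-reaction product / intermediate A / isomer of the product / intermediate D)
* which of these there is most of at the end, counted by the starting material in it, south-east (target / over-reaction product / intermediate A / isomer of the product / intermediate D)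
* how much there is at the end of the one of these that leads, in percent of the starting material charged: south
* how much there is at the end of the one of these that leads, in percent of the starting material charged: south-west
* how much there is at the end of the one of these that leads, in percent of the starting material charged: south-east

Tuesday's run shows where that count stops. At 2.50 h it held 7.0% of intermediate A against 7.2% of target, 1.3% of over-reaction product and 0.2% of isomer. I called the parts in intermediates A and D per part in those three products the split (a selectivity factor), and it read 0.805, with the scatter of the readings in it. By 20.0 h the same count read 0.990, higher, and I read that rise as a sign of reagent being used, though reagent itself was not read. So I took one route to need reagent and the other not, which makes the split go inversely with the reagent concentration. Multiplying the first split by Tuesday's reagent concentration gives the balance level, the reagent concentration at which the two routes take starting material equally: 0.0362 M.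

South started at 0.0300 M, a ratio of 0.829 to the balance level and so below it. That is the border: the bench count assumes the starting material waits for reagent, but in south I reckoned the reagent-free route ahead from the start. For the start of south the split reckoned to 1.21, which put 54.7% of what the count sees on the reagent-free side, and I expected more as reagent fell. In Tuesday's run the readings of intermediate A had gone flat, from 17.1% to 17.7%, while intermediate D climbed, so I expected intermediate D to lead in south, south-west and south-east.

The forecast named target for south at 25%, calling it “a near tie”, then intermediate D at 42% for south-west and intermediate D at 52% for south-east. We differed on south.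

South gave intermediate D at 40.0%, with target at 18.9%; south-west gave intermediate D at 52.9%; south-east gave intermediate D at 56.8%.

    starting material + reagent → target (k = 0.0140 L mol⁻¹ min⁻¹)
    starting material → intermediate A (k = 4.90 × 10⁻⁴ min⁻¹)
    starting material + reagent ⇌ intermediate B (K = 27.0 L mol⁻¹, k = 0.00510 L mol⁻¹ min⁻¹)
    intermediate B ⇌ intermediate C (K = 2.60, k = 0.00160 min⁻¹)
    intermediate A ⇌ intermediate D (K = 47.0, k = 8.50 × 10⁻⁴ min⁻¹)
    reagent + intermediate D ⇌ intermediate E (K = 43.0 L mol⁻¹, k = 0.0130 L mol⁻¹ min⁻¹)
    reagent + target → over-reaction product (k = 0.00770 L mol⁻¹ min⁻¹)
    target ⇌ isomer of the product (K = 13.0, k = 5.20 × 10⁻⁵ min⁻¹)

South, which started below the balance level 0.0362 M, stood at 2.5 d at a count of 1.82, summed over its whole run, with reagent down to 20.9% of its charge. A neighbouring flask, like south but charged with 0.020 M of starting material at the same equivalents, started at 0.0120 M of reagent, a third of the balance level, so for its start the split reckoned to 3.02. At 2.50 d that flask held 48.4% of intermediate D and 12.9% of intermediate A against 13.2% of target, 2.23% of over-reaction product and 1.99% of isomer, a count, summed over its whole run, of 3.52.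

The earlier runs and the new flask were computed with made-up constants.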